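**Plan**
- The quinone is carried as its 2,5-dimethoxyarene and unmasked last. The butenolide C3=C4 bond is cut by ring-closing metathesis, and the ester C–O bond is cut back to an allylic alcohol and 2-homoprenylacrylic acid.
- Key cut: the E-trisubstituted olefin next to the quinone ring, ring–CH2–CH=C(CH3)–CH2, is opened at its C–CH3 bond and at its vinyl CH–benzylic CH2 bond. This gives a terminal alkyne, trimethylaluminium and a benzylic chloride.
- The inner olefin CH2–C(CH3)=CH–CH2 is cut the same way into an alkyne, trimethylaluminium and a homopropargylzinc reagent.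
- Forward, the chain grows from the carbinol end: C6 enynol, methylalumination–iodination, alkyl–alkenyl coupling, terminal enyne, three-component coupling with the arene, ester, then the butenolide as the only ring formed.
- The single stereocentre (S, lactone C5) comes from (S)-epichlorohydrin and its C–O bond is never broken. Both E olefins come from syn-carbometalation with retention in the couplings.

Key step: step 12

Remark: (S)-epichlorohydrin, (4-bromobut-1-yn-1-yl)trimethylsilane and 5-bromo-2-methylpent-2-ene are taken as commercial. The stereocentre is drawn from the chiral pool so that no resolution is needed.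

**Route**

Step 1
Reactants: 1 (S)-epichlorohydrin; 2 trimethylsilylacetylene
Product: 4 (S)-1-chloro-5-(trimethylsilyl)pent-4-yn-2-ol, via lithium (trimethylsilyl)acetylide 3 (not isolated)
Conditions: 2, n-BuLi, THF, −78 °C; BF3·OEt2; then 1, −78 °C; H2O quench
Reagents that add atoms: none
Why: BF3-assisted opening of the epoxide by the lithium acetylide at its unsubstituted carbon (Yamaguchi alkynylation) leaves the C–O stereocentre untouched, so the S configuration of 1 should pass into 4.

Step 2
Reactants: 4 (S)-1-chloro-5-(trimethylsilyl)pent-4-yn-2-ol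
Product: 6 (S)-6-(trimethylsilyl)hex-1-en-5-yn-3-ol, via epoxide (S)-trimethyl[3-(oxiran-2-yl)prop-1-yn-1-yl]silane 5 (not isolated)
Conditions: Me3S+ I− (4 equiv), n-BuLi (4 equiv), THF, −20 °C; then 4, −20 °C → rt
Reagents that add atoms: trimethylsulfonium iodide, C[S+](C)C.[I-]
Why: Excess dimethylsulfonium methylide closes the chlorohydrin to epoxide 5 (Williamson closure), opens it at the terminal carbon and eliminates dimethyl sulfide from the betaine, the known one-carbon epoxide-to-allylic-alcohol homologation; the carbinol C–O bond is never broken.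

Step 3
Reactants: 6 (S)-6-(trimethylsilyl)hex-1-en-5-yn-3-ol
Product: 7 (S)-tert-butyldimethyl{[6-(trimethylsilyl)hex-1-en-5-yn-3-yl]oxy}silane
Conditions: TBSCl, imidazole, DMF, rt
Reagents that add atoms: tert-butyldimethylsilyl chloride, CC(C)(C)[Si](C)(C)Cl
Why: Corey silylation of a secondary alcohol; the ether should withstand the organoaluminium, organozinc and carbonate steps that follow.

Step 4
Reactants: 7 (S)-tert-butyldimethyl{[6-(trimethylsilyl)hex-1-en-5-yn-3-yl]oxy}silane
Product: 8 (S)-tert-butyl(hex-1-en-5-yn-3-yloxy)dimethylsilane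
Conditions: K2CO3, MeOH, rt
Reagents that add atoms: none
Why: Base-catalysed methanolysis cleaves the alkynyl C–Si bond selectively, since a secondary TBS ether is stable to carbonate in methanol.

Step 5
Reactants: 8 (S)-tert-butyl(hex-1-en-5-yn-3-yloxy)dimethylsilane; 9 trimethylaluminium
Product: 11 (S,E)-tert-butyl[(6-iodo-5-methylhexa-1,5-dien-3-yl)oxy]dimethylsilane, via alkenyl(dimethyl)alane 10 (not isolated)
Conditions: 9 (3 equiv), Cp2ZrCl2 (0.3 equiv), CH2Cl2, 0 °C → rt; then I2, THF, −30 → 0 °C
Reagents that add atoms: iodine, II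
Why: Negishi zirconium-catalysed methylalumination adds CH3 and Al syn with the metal on the terminal carbon, and iodinolysis with retention should give the E-iodide; the vinyl group and the silyl ether react far more slowly than the alkyne.

Step 6
Reactants: 11 (S,E)-tert-butyl[(6-iodo-5-methylhexa-1,5-dien-3-yl)oxy]dimethylsilane; 12 (4-bromobut-1-yn-1-yl)trimethylsilane
Product: 14 (S,E)-tert-butyldimethyl{[5-methyl-10-(trimethylsilyl)deca-1,5-dien-9-yn-3-yl]oxy}silane, via [4-(trimethylsilyl)but-3-yn-1-yl]zinc bromide 13 (not isolated)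
Conditions: 12, Zn dust, LiCl, THF, 50 °C; then 11, Pd(PPh3)4 (5 mol%), THF, rt
Reagents that add atoms: none
Why: Negishi alkyl–alkenyl cross-coupling: the alkenyl iodide adds oxidatively to zerovalent palladium, the homopropargylzinc transmetalates and reductive elimination keeps the E geometry; homopropargylzinc reagents are established partners for this 1,5-enyne construction.

Step 7
Reactants: 14 (S,E)-tert-butyldimethyl{[5-methyl-10-(trimethylsilyl)deca-1,5-dien-9-yn-3-yl]oxy}silane
Product: 15 (S,5E)-3-(tert-butyldimethylsilyloxy)-5-methyldeca-1,5-dien-9-yne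
Conditions: K2CO3, MeOH, rt
Reagents that add atoms: none
Why: Carbonate-catalysed methanolysis of the alkynylsilane, as in step 4, should free the terminal alkyne without touching the TBS ether.

Step 8
Reactants: 16 4-methoxy-2-methylphenol
Product: 17 2-hydroxy-5-methoxy-3-methylbenzaldehyde
Conditions: MgCl2, Et3N, (CH2O)n, MeCN, reflux
Reagents that add atoms: paraformaldehyde (as formaldehyde), C=O
Why: Magnesium-mediated ortho-formylation of a phenol (Casnati–Skattebøl); the magnesium phenoxide delivers formaldehyde to the only free ortho position and a second formaldehyde oxidises the benzylic alkoxide to the aldehyde.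

Step 9
Reactants: 17 2-hydroxy-5-methoxy-3-methylbenzaldehyde
Product: 18 2,5-dimethoxy-3-methylbenzaldehyde
Conditions: MeI, K2CO3, DMF, rt → 50 °C
Reagents that add atoms: iodomethane, CI
Why: Williamson O-methylation of the phenoxide.

Step 10
Reactants: 18 2,5-dimethoxy-3-methylbenzaldehyde
Product: 19 (2,5-dimethoxy-3-methylphenyl)methanol
Conditions: NaBH4, MeOH, 0 °C
Reagents that add atoms: none
Why: Borohydride reduction of an aryl aldehyde to the benzylic alcohol.

Step 11
Reactants: 19 (2,5-dimethoxy-3-methylphenyl)methanol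
Product: 20 1-(chloromethyl)-2,5-dimethoxy-3-methylbenzene
Conditions: SOCl2, CH2Cl2, 0 °C → rt
Reagents that add atoms: thionyl chloride, O=S(Cl)Cl
Why: Chlorodehydroxylation of a benzylic alcohol through its chlorosulfite; the chloride should be used promptly because the ring is electron-rich.

Step 12
Reactants: 15 (S,5E)-3-(tert-butyldimethylsilyloxy)-5-methyldeca-1,5-dien-9-yne; 9 trimethylaluminium; 20 1-(chloromethyl)-2,5-dimethoxy-3-methylbenzene
Product: 22 (S,5E,9E)-3-(tert-butyldimethylsilyloxy)-11-(2,5-dimethoxy-3-methylphenyl)-5,9-dimethylundeca-1,5,9-triene, via alkenyl(dimethyl)alane 21 (not isolated)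
Conditions: 9 (2.5 equiv), Cp2ZrCl2 (0.5 equiv), ClCH2CH2Cl, 0 °C → rt; volatiles removed in vacuo; then 20, Pd(PPh3)4 (5 mol%), THF, rt
Reagents that add atoms: none
Why: Cp2ZrCl2 and Me3Al form a methylzirconium–aluminium species that adds CH3 and metal syn across the terminal C≡C of 15 with the metal on the unhindered CH, and exchange to aluminium gives the E-alkenylalane 21 (Negishi zirconium-catalysed methylalumination). Once free Me3Al is pumped off, the benzylic C–Cl bond of 20 adds oxidatively to the zerovalent palladium of Pd(PPh3)4, the alkenyl group passes from aluminium to divalent palladium, and reductive elimination joins vinyl CH to benzylic CH2 with retention of geometry (palladium-catalysed alkenylalane–benzyl halide cross-coupling). The C–CH3 bond and the vinyl–benzyl bond of the arene-side olefin are thus made in one flask; no ring closes and no stereocentre is formed, the S carbinol centre being a remote spectator. The step needs regio- and syn-selective carbometalation and reaction of the alkyne ahead of the two olefins; the single terminal alkyne reacts far faster than the vinyl group or the trisubstituted olefin, and the silyl ether is inert to Me3Al at room temperature. A benzylic electrophile has no allylic terminus, so neither SN2'-type transposition nor E/Z scrambling can occur, and removing free Me3Al suppresses methyl transfer to the benzylpalladium intermediate.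

Step 13
Reactants: 22 (S,5E,9E)-3-(tert-butyldimethylsilyloxy)-11-(2,5-dimethoxy-3-methylphenyl)-5,9-dimethylundeca-1,5,9-triene
Product: 23 (S,5E,9E)-11-(2,5-dimethoxy-3-methylphenyl)-5,9-dimethylundeca-1,5,9-trien-3-ol
Conditions: TBAF, THF, rt
Reagents that add atoms: none
Why: Fluoride-mediated cleavage of the silyl ether, driven by the Si–F bond, should free the allylic alcohol without affecting the olefins or aryl ethers.

Step 14
Reactants: 24 diethyl malonate; 25 5-bromo-2-methylpent-2-ene
Product: 26 diethyl 2-(4-methylpent-3-en-1-yl)malonate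
Conditions: NaOEt, EtOH, 24 (2 equiv), reflux
Reagents that add atoms: none
Why: Malonic ester alkylation (SN2 at a primary bromide); excess malonate keeps the medium free of ethoxide and so limits dialkylation and elimination of the homoallylic bromide.

Step 15
Reactants: 26 diethyl 2-(4-methylpent-3-en-1-yl)malonate
Product: 27 2-(4-methylpent-3-en-1-yl)malonic acid
Conditions: KOH, EtOH/H2O, reflux; then aq. HCl, 0 °C
Reagents that add atoms: potassium hydroxide, [K+].[OH-]
Why: Saponification of both esters; cold acidification gives the diacid without hydrating the trisubstituted olefin.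

Step 16
Reactants: 27 2-(4-methylpent-3-en-1-yl)malonic acid
Product: 28 6-methyl-2-methylidenehept-5-enoic acid
Conditions: (CH2O)n, Et2NH, EtOAc, reflux
Reagents that add atoms: paraformaldehyde (as formaldehyde), C=O
Why: Mannich condensation of the monosubstituted malonic acid with formaldehyde and diethylamine, followed by decarboxylative elimination of the amine, is the classical route to 2-alkylacrylic acids.

Step 17
Reactants: 23 (S,5E,9E)-11-(2,5-dimethoxy-3-methylphenyl)-5,9-dimethylundeca-1,5,9-trien-3-ol; 28 6-methyl-2-methylidenehept-5-enoic acid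
Product: 29 (S,5E,9E)-11-(2,5-dimethoxy-3-methylphenyl)-5,9-dimethylundeca-1,5,9-trien-3-yl 6-methyl-2-methylidenehept-5-enoate
Conditions: DCC, DMAP (cat.), CH2Cl2, 0 °C → rt
Reagents that add atoms: none
Why: Steglich esterification acylates the alcohol oxygen, so the carbinol C–O bond and its S configuration are retained; the α-substituent on the acrylic acid suppresses conjugate addition.

Step 18
Reactants: 29 (S,5E,9E)-11-(2,5-dimethoxy-3-methylphenyl)-5,9-dimethylundeca-1,5,9-trien-3-yl 6-methyl-2-methylidenehept-5-enoate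
Product: 30 (S)-5-[(2E,6E)-8-(2,5-dimethoxy-3-methylphenyl)-2,6-dimethylocta-2,6-dien-1-yl]-3-(4-methylpent-3-en-1-yl)furan-2(5H)-one
Conditions: second-generation Grubbs catalyst (H2IMes)(PCy3)Cl2Ru=CHPh (5–10 mol%), CH2Cl2 (5 mM), reflux
Reagents that add atoms: none
Why: Ring-closing metathesis: the carbene loads on the monosubstituted vinyl group and closes onto the 1,1-disubstituted acrylate olefin to give the five-membered butenolide with loss of ethene; closure onto any trisubstituted olefin would need a four- or eight-membered ring and should not compete.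

Step 19
Reactants: 30 (S)-5-[(2E,6E)-8-(2,5-dimethoxy-3-methylphenyl)-2,6-dimethylocta-2,6-dien-1-yl]-3-(4-methylpent-3-en-1-yl)furan-2(5H)-one
Product: 31 (S)-5-[(2E,6E)-2,6-dimethyl-8-(5-methyl-3,6-dioxocyclohexa-1,4-dien-1-yl)octa-2,6-dien-1-yl]-3-(4-methylpent-3-en-1-yl)furan-2(5H)-one
Conditions: (NH4)2Ce(NO3)6 (2.5 equiv), MeCN/H2O (2:1), 0 °C
Reagents that add atoms: water, O
Why: Oxidative demethylation of a 1,4-dimethoxyarene by tetravalent cerium: two one-electron oxidations with water attack at the ipso carbons give the para-quinone; isolated trisubstituted olefins and the butenolide are known to tolerate these brief, cold conditions.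

**Compound list**

1 | (S)-epichlorohydrin | ClC[C@@H]1CO1 | starting material
2 | trimethylsilylacetylene | C#C[Si](C)(C)C | starting material
3 | lithium (trimethylsilyl)acetylide | [Li]C#C[Si](C)(C)C | intermediate (not isolated)
4 | (S)-1-chloro-5-(trimethylsilyl)pent-4-yn-2-ol | ClC[C@@H](O)CC#C[Si](C)(C)C | intermediate
5 | (S)-trimethyl[3-(oxiran-2-yl)prop-1-yn-1-yl]silane | C1[C@@H](O1)CC#C[Si](C)(C)C | intermediate (not isolated)
6 | (S)-6-(trimethylsilyl)hex-1-en-5-yn-3-ol | C=C[C@@H](O)CC#C[Si](C)(C)C | intermediate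
7 | (S)-tert-butyldimethyl{[6-(trimethylsilyl)hex-1-en-5-yn-3-yl]oxy}silane | C=C[C@@H](O[Si](C)(C)C(C)(C)C)CC#C[Si](C)(C)C | intermediate
8 | (S)-tert-butyl(hex-1-en-5-yn-3-yloxy)dimethylsilane | C=C[C@@H](O[Si](C)(C)C(C)(C)C)CC#C | intermediate
9 | trimethylaluminium | C[Al](C)C | starting material
10 | (S,E)-[4-(tert-butyldimethylsilyloxy)-2-methylhexa-1,5-dien-1-yl]dimethylalane | C=C[C@@H](O[Si](C)(C)C(C)(C)C)C/C(C)=C/[Al](C)C | intermediate (not isolated)
11 | (S,E)-tert-butyl[(6-iodo-5-methylhexa-1,5-dien-3-yl)oxy]dimethylsilane | C=C[C@@H](O[Si](C)(C)C(C)(C)C)C/C(C)=C/I | intermediate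
12 | (4-bromobut-1-yn-1-yl)trimethylsilane | C[Si](C)(C)C#CCCBr | starting material
13 | [4-(trimethylsilyl)but-3-yn-1-yl]zinc bromide | C[Si](C)(C)C#CCC[Zn]Br | intermediate (not isolated)
14 | (S,E)-tert-butyldimethyl{[5-methyl-10-(trimethylsilyl)deca-1,5-dien-9-yn-3-yl]oxy}silane | C=C[C@@H](O[Si](C)(C)C(C)(C)C)C/C(C)=C/CCC#C[Si](C)(C)C | intermediate
15 | (S,5E)-3-(tert-butyldimethylsilyloxy)-5-methyldeca-1,5-dien-9-yne | C=C[C@@H](O[Si](C)(C)C(C)(C)C)C/C(C)=C/CCC#C | intermediate
16 | 4-methoxy-2-methylphenol | COc1ccc(O)c(C)c1 | starting material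
17 | 2-hydroxy-5-methoxy-3-methylbenzaldehyde | COc1cc(C)c(O)c(C=O)c1 | intermediate
18 | 2,5-dimethoxy-3-methylbenzaldehyde | COc1cc(C)c(OC)c(C=O)c1 | intermediate
19 | (2,5-dimethoxy-3-methylphenyl)methanol | COc1cc(C)c(OC)c(CO)c1 | intermediate
20 | 1-(chloromethyl)-2,5-dimethoxy-3-methylbenzene | COc1cc(C)c(OC)c(CCl)c1 | intermediate
21 | (S,1E,5E)-[8-(tert-butyldimethylsilyloxy)-2,6-dimethyldeca-1,5,9-trien-1-yl]dimethylalane | C=C[C@@H](O[Si](C)(C)C(C)(C)C)C/C(C)=C/CC/C(C)=C/[Al](C)C | intermediate (not isolated)
22 | (S,5E,9E)-3-(tert-butyldimethylsilyloxy)-11-(2,5-dimethoxy-3-methylphenyl)-5,9-dimethylundeca-1,5,9-triene | COc1cc(C)c(OC)c(C/C=C(\C)CC/C=C(\C)C[C@H](O[Si](C)(C)C(C)(C)C)C=C)c1 | intermediate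
23 | (S,5E,9E)-11-(2,5-dimethoxy-3-methylphenyl)-5,9-dimethylundeca-1,5,9-trien-3-ol | COc1cc(C)c(OC)c(C/C=C(\C)CC/C=C(\C)C[C@H](O)C=C)c1 | intermediate
24 | diethyl malonate | CCOC(=O)CC(=O)OCC | starting material
25 | 5-bromo-2-methylpent-2-ene | CC(C)=CCCBr | starting material
26 | diethyl 2-(4-methylpent-3-en-1-yl)malonate | CCOC(=O)C(CCC=C(C)C)C(=O)OCC | intermediate
27 | 2-(4-methylpent-3-en-1-yl)malonic acid | OC(=O)C(CCC=C(C)C)C(O)=O | intermediate
28 | 6-methyl-2-methylidenehept-5-enoic acid | C=C(CCC=C(C)C)C(=O)O | intermediate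
29 | (S,5E,9E)-11-(2,5-dimethoxy-3-methylphenyl)-5,9-dimethylundeca-1,5,9-trien-3-yl 6-methyl-2-methylidenehept-5-enoate | COc1cc(C)c(OC)c(C/C=C(\C)CC/C=C(\C)C[C@H](OC(=O)C(=C)CCC=C(C)C)C=C)c1 | intermediate
30 | (S)-5-[(2E,6E)-8-(2,5-dimethoxy-3-methylphenyl)-2,6-dimethylocta-2,6-dien-1-yl]-3-(4-methylpent-3-en-1-yl)furan-2(5H)-one | CC(C)=CCCC1=C[C@H](C/C(C)=C/CC/C(C)=C/Cc2cc(OC)cc(C)c2OC)OC1=O | intermediate
31 | (S)-5-[(2E,6E)-2,6-dimethyl-8-(5-methyl-3,6-dioxocyclohexa-1,4-dien-1-yl)octa-2,6-dien-1-yl]-3-(4-methylpent-3-en-1-yl)furan-2(5H)-one | CC(C)=CCCC1=C[C@H](C/C(C)=C/CC/C(C)=C/CC2=CC(=O)C=C(C)C2=O)OC1=O | target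

**Step count**

Total: 19 steps. Longest linear sequence: 12 steps (steps 1–7, 12, 13, 17, 18, 19).

**Steps most likely to fail**

Step 12. The carbometalation may stall, or residual methylaluminium species may transfer methyl to the benzylpalladium intermediate. The benzylic chloride may also homocouple if transfer of the alkenyl group from aluminium is slow. The fallback separates the two events and reverses the polarity of the coupling. It sets out from 15: the same methylalumination with 9 and Cp2ZrCl2 is quenched with I2 to give the isolable (S,5E,9E)-3-(tert-butyldimethylsilyloxy)-10-iodo-5,9-dimethyldeca-1,5,9-triene F1. Chloride 20 is converted with Zn dust and LiCl in THF into (2,5-dimethoxy-3-methylbenzyl)zinc chloride F2. Negishi coupling of F1 with F2 under Pd(PPh3)4 should then give 22, where the route is rejoined.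

Step 18. Closure onto the hindered, electron-poor 1,1-disubstituted acrylate olefin may be slow. The ruthenium carbene would then have time to engage the trisubstituted olefins, with loss of isobutene from the prenyl terminus or oligomerisation. The fallback closes an unsubstituted acrylate and adds the side chain afterwards. It sets out from 23: acryloyl chloride and Et3N give (S,5E,9E)-11-(2,5-dimethoxy-3-methylphenyl)-5,9-dimethylundeca-1,5,9-trien-3-yl acrylate F3. Ring-closing metathesis with the second-generation Grubbs catalyst gives (S)-5-[(2E,6E)-8-(2,5-dimethoxy-3-methylphenyl)-2,6-dimethylocta-2,6-dien-1-yl]furan-2(5H)-one F4. Iodination with I2 and pyridine in CH2Cl2 gives (S)-5-[(2E,6E)-8-(2,5-dimethoxy-3-methylphenyl)-2,6-dimethylocta-2,6-dien-1-yl]-3-iodofuran-2(5H)-one F5. Negishi coupling of F5 with (4-methylpent-3-en-1-yl)zinc bromide F6, made from 25 with Zn dust and LiCl, under Pd(PPh3)4 should give 30, where the route is rejoined.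

Step 6. Zinc insertion into the bromide may be incomplete, and the alkylpalladium intermediate may undergo β-hydride elimination, leading to reduction of the iodide and homocoupling. The fallback builds the same 1,5-enyne by allylic alkylation instead of cross-coupling. It sets out from 8: the alkenylalane 10, generated as in step 5, is trapped with paraformaldehyde to give (S,2E)-5-(tert-butyldimethylsilyloxy)-3-methylhepta-2,6-dien-1-ol F7. CBr4 and PPh3 in CH2Cl2 convert it into (S,E)-[(7-bromo-5-methylhepta-1,5-dien-3-yl)oxy](tert-butyl)dimethylsilane F8. SN2 displacement by [3-(trimethylsilyl)prop-2-yn-1-yl]lithium F9, made from 1-(trimethylsilyl)propyne and n-BuLi in THF at −78 °C, should give 14, where the route is rejoined.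

**Further compounds**

F1 | step 12 | (S,5E,9E)-3-(tert-butyldimethylsilyloxy)-10-iodo-5,9-dimethyldeca-1,5,9-triene | C=C[C@@H](O[Si](C)(C)C(C)(C)C)C/C(C)=C/CC/C(C)=C/I
F2 | step 12 | (2,5-dimethoxy-3-methylbenzyl)zinc chloride | COc1cc(C)c(OC)c(C[Zn]Cl)c1
F3 | step 18 | (S,5E,9E)-11-(2,5-dimethoxy-3-methylphenyl)-5,9-dimethylundeca-1,5,9-trien-3-yl acrylate | COc1cc(C)c(OC)c(C/C=C(\C)CC/C=C(\C)C[C@H](OC(=O)C=C)C=C)c1
F4 | step 18 | (S)-5-[(2E,6E)-8-(2,5-dimethoxy-3-methylphenyl)-2,6-dimethylocta-2,6-dien-1-yl]furan-2(5H)-one | O=C1C=C[C@H](C/C(C)=C/CC/C(C)=C/Cc2cc(OC)cc(C)c2OC)O1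
F5 | step 18 | (S)-5-[(2E,6E)-8-(2,5-dimethoxy-3-methylphenyl)-2,6-dimethylocta-2,6-dien-1-yl]-3-iodofuran-2(5H)-one | O=C1C(I)=C[C@H](C/C(C)=C/CC/C(C)=C/Cc2cc(OC)cc(C)c2OC)O1
F6 | step 18 | (4-methylpent-3-en-1-yl)zinc bromide | CC(C)=CCC[Zn]Br
F7 | step 6 | (S,2E)-5-(tert-butyldimethylsilyloxy)-3-methylhepta-2,6-dien-1-ol | C=C[C@@H](O[Si](C)(C)C(C)(C)C)C/C(C)=C/CO
F8 | step 6 | (S,E)-[(7-bromo-5-methylhepta-1,5-dien-3-yl)oxy](tert-butyl)dimethylsilane | C=C[C@@H](O[Si](C)(C)C(C)(C)C)C/C(C)=C/CBr
F9 | step 6 | [3-(trimethylsilyl)prop-2-yn-1-yl]lithium | [Li]CC#C[Si](C)(C)C
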